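The target is opened at two bonds, C5–C6 in the 1,2-dioxane ring and C4–O in the γ-lactone ring. The feature used is that C4, a carbon able to carry a tertiary cation, lies between C5 and the lactone oxygen, with both peroxide carbons (C3 and C6) close by. A single Lewis-acid treatment of an open-chain methoxy peroxyketal should expel methoxide, join the alkene terminus C5 to the C6 peroxycarbenium carbon and let the ester carbonyl capture the C4 cation with loss of isobutene, so that C3 alone dictates C4 and C6. The precursor joins (R)-tert-butyl 3-hydroperoxy-4-methylpent-4-enoate to an aryl-substituted alkynyl methyl ketone as its mixed ketal.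

Key step: step 9

Remarks
- Numbering: C1 lactone carbonyl, C2 CH2, C3 CH–OO, C4 C(Me)–O, C5 ring CH2, C6 C(Me)(chain)–OO, chain C7–C16. The target is (3R,4R,6S) in this numbering, (3S,4aR,7aR) in the fused-ring name.
- Assumption (step 3): the peroxidase is taken to reduce the 3S hydroperoxide faster and leave the 3R enantiomer. The sense must be checked on recovered 4 (PPh3 reduction, MTPA esters); the fallback for step 3 does not depend on it.
- Structure correction: alkyne 17 is a 7,7,8,8-tetradehydro derivative of 18. Its C6 descriptor is R only because the alkynyl carbon outranks C5; the arrangement in space is that of the target.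
- Starting materials: 1, 5, 7 and 10 are commercial; 1,8-dibromooctane and but-3-yn-2-one were chosen so that the aryl–alkyl bond is made without a free terminal alkyne present.

Step 1
Reactants: 1 4-methylpent-3-enoic acid
Product: 2 tert-butyl 4-methylpent-3-enoate
Conditions: t-BuOC(=NH)CCl3 (2 equiv), cyclohexane/CH2Cl2, rt
Reagents that add atoms: tert-butyl 2,2,2-trichloroacetimidate, CC(C)(C)OC(=N)C(Cl)(Cl)Cl
Why: Imidate esterification, in which the carboxylic acid itself protonates the imidate and is O-alkylated, so neither strong acid (lactonisation of this β,γ-unsaturated acid) nor base (shift of the double bond into conjugation) is needed.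

Step 2
Reactants: 2 tert-butyl 4-methylpent-3-enoate
Product: 3 rac-tert-butyl 3-hydroperoxy-4-methylpent-4-enoate
Conditions: O2, tetraphenylporphyrin (cat.), visible light, CH2Cl2, 0 °C
Reagents that add atoms: dioxygen, O=O
Why: Schenck ene reaction of singlet oxygen with a trisubstituted alkene, in which hydrogen should be taken from the geminal methyl groups in preference to the electron-poor C2–H bonds, giving the secondary allylic hydroperoxide with the isopropenyl group; C3 forms racemic and the conjugated tertiary regioisomer would be removed by chromatography.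

Step 3
Reactants: 3 rac-tert-butyl 3-hydroperoxy-4-methylpent-4-enoate
Product: 4 tert-butyl (3R)-3-hydroperoxy-4-methylpent-4-enoate
Conditions: horseradish peroxidase (cat.), guaiacol (1 equiv), phosphate buffer pH 6, rt, to just over half conversion; chromatography
Reagents that add atoms: none
Why: Peroxidase-catalysed kinetic resolution of a secondary hydroperoxide, in which the enzyme reduces one enantiomer to the alcohol with guaiacol as reductant and leaves the other, here taken to be 3R, so that C3 becomes the single stereocentre carried into the key step.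

Step 4
Reactants: 5 4-bromophenol
Product: 6 (4-bromophenoxy)(tert-butyl)dimethylsilane
Conditions: TBSCl, imidazole, CH2Cl2, rt
Reagents that add atoms: tert-butyldimethylsilyl chloride, CC(C)(C)[Si](C)(C)Cl
Why: Imidazole-promoted silylation of a phenol, giving an aryl silyl ether that tolerates Grignard formation, acetylide alkylation and low-temperature Lewis acid.

Step 5
Reactants: 6 (4-bromophenoxy)(tert-butyl)dimethylsilane; 7 1,8-dibromooctane
Product: 9 [4-(8-bromooctyl)phenoxy](tert-butyl)dimethylsilane, via arylmagnesium bromide 8 (not isolated)
Conditions: Mg, THF, 45 °C; then 7 (3 equiv), Li2CuCl4 (3 mol%), THF/NMP, −10 °C → rt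
Reagents that add atoms: none
Why: Copper-catalysed cross-coupling of an aryl Grignard reagent with a primary alkyl bromide (Kochi-type), with the excess of symmetrical dibromide suppressing double arylation.

Step 6
Reactants: 10 but-3-yn-2-one
Product: 11 3,3-dimethoxybut-1-yne
Conditions: HC(OMe)3, MeOH, TsOH·H2O (cat.), 0 °C → rt; K2CO3, distillation
Reagents that add atoms: trimethyl orthoformate, COC(OC)OC
Why: Acid-catalysed ketalisation driven by the orthoformate, where under anhydrous acid the carbonyl group should react faster than methanol adds to the triple bond.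

Step 7
Reactants: 11 3,3-dimethoxybut-1-yne; 9 [4-(8-bromooctyl)phenoxy](tert-butyl)dimethylsilane
Product: 13 tert-butyl[4-(11,11-dimethoxydodec-9-yn-1-yl)phenoxy]dimethylsilane, via lithium acetylide 12 (not isolated)
Conditions: n-BuLi, THF, −78 °C; then 9, NaI (cat.), DMPU, −78 °C → rt
Reagents that add atoms: none
Why: SN2 alkylation of a lithium acetylide by a primary halide (iodide formed in situ, Finkelstein) in a dipolar cosolvent, with the ketal inert to the base and the hindered aryl silyl ether expected to survive.

Step 8
Reactants: 4 tert-butyl (3R)-3-hydroperoxy-4-methylpent-4-enoate; 13 tert-butyl[4-(11,11-dimethoxydodec-9-yn-1-yl)phenoxy]dimethylsilane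
Product: 14 tert-butyl (3R)-3-{[12-(4-{[tert-butyl(dimethyl)silyl]oxy}phenyl)-2-methoxydodec-3-yn-2-yl]peroxy}-4-methylpent-4-enoate (both epimers at the peroxyketal carbon)
Conditions: 13 (1.5 equiv), CSA (5 mol%), 4 Å MS, CH2Cl2, 0 °C → rt; Et3N quench
Reagents that add atoms: none
Why: Acid-catalysed transketalisation, in which the ketal ionises to an alkynyl oxocarbenium ion that the hydroperoxide oxygen captures; a second exchange would need the less stabilised peroxycarbenium ion and should stay slow, C3 is untouched, and the new ketal centre (both epimers) is ionised in the next step.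

Step 9
Reactants: 14 tert-butyl (3R)-3-{[12-(4-{[tert-butyl(dimethyl)silyl]oxy}phenyl)-2-methoxydodec-3-yn-2-yl]peroxy}-4-methylpent-4-enoate
Product: 17 (3R,4aR,7aR)-3-[10-(4-{[tert-butyl(dimethyl)silyl]oxy}phenyl)dec-1-yn-1-yl]-3,4a-dimethyltetrahydrofuro[3,2-c][1,2]dioxin-6(3H)-one (7,7,8,8-tetradehydroplakortolide S TBS ether), via peroxycarbenium triflate 15 (not isolated), via dioxanyl cation 16 (not isolated)
Conditions: TMSOTf (1.2 equiv), 2,6-di-tert-butyl-4-methylpyridine (1.5 equiv), CH2Cl2 (0.01 M), −78 → −40 °C; NaHCO3 quench
Reagents that add atoms: none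
Why: TMSOTf takes the methoxy group from the ether oxygen of the ketal (as TMSOMe) to give the alkynyl peroxycarbenium ion 15, the unsubstituted alkene carbon C5 adds to C6 and leaves the tertiary C4 cation 16, and the ester carbonyl oxygen closes onto C4 while the tert-butyl group departs as isobutene, the hindered pyridine binding the triflic acid. The closest known reaction types are the Lewis-acid cyclisation of unsaturated monoperoxyketals through peroxycarbenium ions to 1,2-dioxanes (a peroxy variant of the Prins cyclisation) and cation–olefin cyclisations that end in lactones by capture with a tert-butyl ester. The 1,2-dioxane closes 6-endo-trig through a chair-like transition state, the γ-lactone by 5-exo attack of the carbonyl oxygen on the cation. C4 is controlled by the tether, because the two-atom arm on C3 reaches C4 only from its own face and gives the cis ring fusion; C6 is controlled by C3 through the chair, in which the rod-shaped alkynyl group sits cis to the O–O bond and becomes axial while the C6 methyl group and the C3 arm are equatorial. The step needs ionisation at the methoxy and not at the peroxy oxygen, 6-endo attack at C6 and not at the remote alkyne carbon, and 1,4-induction from C3 to C6; these should follow from the higher basicity of the ether oxygen, from the six-membered ring size, and from the small steric demand of the alkyne next to methyl, which makes the chair leading to 17 the only one without an axial methyl group.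

Step 10
Reactants: 17 7,7,8,8-tetradehydroplakortolide S TBS ether
Product: 18 (3S,4aR,7aR)-3-[10-(4-{[tert-butyl(dimethyl)silyl]oxy}phenyl)decyl]-3,4a-dimethyltetrahydrofuro[3,2-c][1,2]dioxin-6(3H)-one (plakortolide S TBS ether)
Conditions: KO2C–N=N–CO2K (large excess, in portions), AcOH, MeOH/CH2Cl2, 0 °C → rt, repeated until the intermediate cis-alkene is consumed
Reagents that add atoms: none
Why: Diimide reduction, a concerted syn transfer of H2 to C≡C and then to the cis C=C bond by a reagent that leaves O–O bonds, lactones and aryl silyl ethers alone; no stereocentre is touched.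

Step 11
Reactants: 18 plakortolide S TBS ether
Product: 19 plakortolide S, (3S,4aR,7aR)-3-[10-(4-hydroxyphenyl)decyl]-3,4a-dimethyltetrahydrofuro[3,2-c][1,2]dioxin-6(3H)-one
Conditions: TBAF (1.2 equiv), AcOH (1.5 equiv), THF, 0 °C
Reagents that add atoms: none
Why: Fluoride cleavage of the aryl Si–O bond, with acetic acid buffering the basicity so that the β-peroxy lactone is not opened by E1cB elimination or Kornblum–DeLaMare fragmentation.

Compound list
1 | 4-methylpent-3-enoic acid | CC(C)=CCC(O)=O | starting material
2 | tert-butyl 4-methylpent-3-enoate | CC(C)=CCC(=O)OC(C)(C)C | intermediate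
3 | rac-tert-butyl 3-hydroperoxy-4-methylpent-4-enoate | C=C(C)C(CC(=O)OC(C)(C)C)OO | intermediate
4 | tert-butyl (3R)-3-hydroperoxy-4-methylpent-4-enoate | C=C(C)[C@@H](CC(=O)OC(C)(C)C)OO | intermediate
5 | 4-bromophenol | Oc1ccc(Br)cc1 | starting material
6 | (4-bromophenoxy)(tert-butyl)dimethylsilane | CC(C)(C)[Si](C)(C)Oc1ccc(Br)cc1 | intermediate
7 | 1,8-dibromooctane | BrCCCCCCCCBr | starting material
8 | (4-{[tert-butyl(dimethyl)silyl]oxy}phenyl)magnesium bromide | CC(C)(C)[Si](C)(C)Oc1ccc([Mg]Br)cc1 | intermediate (not isolated)
9 | [4-(8-bromooctyl)phenoxy](tert-butyl)dimethylsilane | CC(C)(C)[Si](C)(C)Oc1ccc(CCCCCCCCBr)cc1 | intermediate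
10 | but-3-yn-2-one | CC(=O)C#C | starting material
11 | 3,3-dimethoxybut-1-yne | COC(C)(OC)C#C | intermediate
12 | lithium 3,3-dimethoxybut-1-yn-1-ide | [Li]C#CC(C)(OC)OC | intermediate (not isolated)
13 | tert-butyl[4-(11,11-dimethoxydodec-9-yn-1-yl)phenoxy]dimethylsilane | COC(C)(OC)C#CCCCCCCCCc1ccc(O[Si](C)(C)C(C)(C)C)cc1 | intermediate
14 | tert-butyl (3R)-3-{[12-(4-{[tert-butyl(dimethyl)silyl]oxy}phenyl)-2-methoxydodec-3-yn-2-yl]peroxy}-4-methylpent-4-enoate; both epimers at the peroxyketal carbon, left open in the SMILES | C=C(C)[C@@H](CC(=O)OC(C)(C)C)OOC(C)(OC)C#CCCCCCCCCc1ccc(O[Si](C)(C)C(C)(C)C)cc1 | intermediate (key-step precursor)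
15 | alkynyl peroxycarbenium triflate from 14 | C=C(C)[C@@H](CC(=O)OC(C)(C)C)O[O+]=C(C)C#CCCCCCCCCc1ccc(O[Si](C)(C)C(C)(C)C)cc1.[O-]S(=O)(=O)C(F)(F)F | intermediate (not isolated)
16 | 1,2-dioxan-4-yl (C4) cation triflate | C[C@]1(C#CCCCCCCCCc2ccc(O[Si](C)(C)C(C)(C)C)cc2)C[C+](C)[C@@H](CC(=O)OC(C)(C)C)OO1.[O-]S(=O)(=O)C(F)(F)F | intermediate (not isolated)
17 | (3R,4aR,7aR)-3-[10-(4-{[tert-butyl(dimethyl)silyl]oxy}phenyl)dec-1-yn-1-yl]-3,4a-dimethyltetrahydrofuro[3,2-c][1,2]dioxin-6(3H)-one | C[C@]1(C#CCCCCCCCCc2ccc(O[Si](C)(C)C(C)(C)C)cc2)C[C@@]2(C)OC(=O)C[C@H]2OO1 | intermediate (key-step product)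
18 | (3S,4aR,7aR)-3-[10-(4-{[tert-butyl(dimethyl)silyl]oxy}phenyl)decyl]-3,4a-dimethyltetrahydrofuro[3,2-c][1,2]dioxin-6(3H)-one | C[C@]1(CCCCCCCCCCc2ccc(O[Si](C)(C)C(C)(C)C)cc2)C[C@@]2(C)OC(=O)C[C@H]2OO1 | intermediate
19 | plakortolide S, (3S,4aR,7aR)-3-[10-(4-hydroxyphenyl)decyl]-3,4a-dimethyltetrahydrofuro[3,2-c][1,2]dioxin-6(3H)-one | C[C@]1(CCCCCCCCCCc2ccc(O)cc2)C[C@@]2(C)OC(=O)C[C@H]2OO1 | target

Total step count: 11.
Longest linear sequence: 7 steps (5 → 6 → 9 → 13 → 14 → 17 → 18 → 19; the branch from 1 through 4 is equally long).

Steps most likely to fail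

1. Step 9. What may go wrong: the ring may close through the other chair, with the C3 arm pseudo-axial, where it no longer eclipses the C4 methyl group (A1,2 strain). With the alkynyl group still axial, that joins C6 with the opposite relative configuration. Lesser risks are ionisation on the peroxide side with Hock-type fragmentation, and proton loss from cation 16 before the lactone closes. The fallback changes the control element and the order of events; it sets out from 13 and 4 and comes back at 18. The triple bond of 13 is saturated while no peroxide is present (H2, Pt/C, EtOAc, trace Et3N) to give tert-butyl[4-(11,11-dimethoxydodecyl)phenoxy]dimethylsilane F1. Transketalisation of F1 with 4 (PPTS, 4 Å MS, CH2Cl2) gives tert-butyl (3R)-3-{[12-(4-{[tert-butyl(dimethyl)silyl]oxy}phenyl)-2-methoxydodecan-2-yl]peroxy}-4-methylpent-4-enoate F2, which is treated with TMSOTf and the hindered pyridine as in step 9. Here the saturated chain is the larger group on the peroxycarbenium carbon, so it should lie trans to O–O and equatorial, with methyl axial. Combined with a pseudo-axial arm this gives the natural relative configuration directly as 18, and step 10 is no longer needed. The methyl/alkyl size difference is small, so the C6 epimers would have to be separated by chromatography.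

2. Step 3. What may go wrong: too little enantiodiscrimination for a hydroperoxide whose two carbon substituents are both of medium size, or reduction of the wrong enantiomer. The fallback sets out from 3 and comes back at 4: preparative HPLC of racemic 3 on a polysaccharide chiral stationary phase. This is a physical separation that gives both enantiomers without relying on an enzyme; the 3R enantiomer is identified by PPh3 reduction of a sample and MTPA ester analysis of the alcohol. No new compound is made (F0).

3. Step 8. What may go wrong: the electron-poor alkynyl ketal may ionise too slowly under acid mild enough for the allylic hydroperoxide, so that acid-induced decomposition of 4 (Hock cleavage) or double exchange to the bis-peroxyketal takes over. The fallback sets out from 13 and 4 and comes back at 14, using addition in place of exchange. Ketal 13 loses methanol with TMSOTf/i-Pr2NEt (CH2Cl2, −20 °C → rt) to give the enol ether tert-butyl[4-(11-methoxydodec-11-en-9-yn-1-yl)phenoxy]dimethylsilane F3. Hydroperoxide 4 then adds across the enol ether double bond under PPTS catalysis (CH2Cl2, 0 °C) with Markovnikov orientation to give 14.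

Further compounds
F1 | step 9 | tert-butyl[4-(11,11-dimethoxydodecyl)phenoxy]dimethylsilane | COC(C)(OC)CCCCCCCCCCc1ccc(O[Si](C)(C)C(C)(C)C)cc1
F2 | step 9 | tert-butyl (3R)-3-{[12-(4-{[tert-butyl(dimethyl)silyl]oxy}phenyl)-2-methoxydodecan-2-yl]peroxy}-4-methylpent-4-enoate (both ketal epimers) | C=C(C)[C@@H](CC(=O)OC(C)(C)C)OOC(C)(OC)CCCCCCCCCCc1ccc(O[Si](C)(C)C(C)(C)C)cc1
F0 | step 3 | none | none
F3 | step 8 | tert-butyl[4-(11-methoxydodec-11-en-9-yn-1-yl)phenoxy]dimethylsilane | C=C(OC)C#CCCCCCCCCc1ccc(O[Si](C)(C)C(C)(C)C)cc1
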